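## Retrosynthetic overview

1. Numbering (labdane): ring A = C1–C5 and C10; ring B = C5–C10; C20 = methyl on C10; C17 on C8; C18 and C19 on C4; chain C11–C12; butenolide C13–C16.
2. The last bond, C12–C13, comes from a B-alkyl Suzuki–Miyaura coupling of a C11=C12 vinyl group (from a C11 acetal) with 3-bromofuran-2(5H)-one; the three CH2OH groups come from one LiAlH4 reduction of a C4 malonate and a C17 ester.
3. Ring B is annulated onto preformed ring A by a sulfone-mediated [3+3] annulation that makes C6–C7 and C9–C10 in one pot; the C6 sulfone is then removed and the C5=C6 alkene reduced to the trans ring fusion.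
4. Enabling feature: C6 and C10 both sit on C5 of ring A, so C6–C5=C10 is one allyl anion (α-end C6 with a removable sulfone, γ-end C10 with the methyl), and C7–C8(C17 ester)–C9 is the methylene, α-carbon and carbinol carbon of a Morita–Baylis–Hillman acetate.
5. Order: ring A (malonate alkylation, ozonolysis, aldol condensation), then ring B (key step), then the butenolide; absolute configuration through a (−)-menthyl ester at C17, separated as diastereomers and cleaved in the LiAlH4 step.

Key step: step 8

Assumption: the menthyl ester is relied on only to make the two mirror-image ring configurations separable as diastereomers in step 8 (the unwanted one is recycled by base), not for asymmetric induction; 11, 12 (60% in water) and 22 are taken as purchasable.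

## Route

Step 1
Reactants: 1 dimethyl allylmalonate; 2 2-(3-chloropropyl)-2-methyl-1,3-dioxolane
Product: 3 dimethyl 2-allyl-2-[3-(2-methyl-1,3-dioxolan-2-yl)propyl]malonate
Conditions: NaH, DMF, 0 °C; then 2, NaI (cat.), 70 °C
Reagents that add atoms: none
Why: Malonate alkylation (SN2, with in situ Finkelstein exchange) should build the quaternary C4 with its two ester carbons C18 and C19, the C1–C3 chain with the masked C10 ketone and the allyl group that becomes C5–C6, and no stereocenter is formed.

Step 2
Reactants: 3 dimethyl 2-allyl-2-[3-(2-methyl-1,3-dioxolan-2-yl)propyl]malonate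
Product: 5 dimethyl 2-[3-(2-methyl-1,3-dioxolan-2-yl)propyl]-2-(2-oxoethyl)malonate, via ozonide 4 (not isolated)
Conditions: O3, CH2Cl2, −78 °C; then PPh3, −78 °C → rt
Reagents that add atoms: ozone | [O-][O+]=O
Why: Ozonolysis with reductive work-up should cleave only the terminal alkene to the C6 aldehyde, since ketal and esters are inert to ozone.

Step 3
Reactants: 5 dimethyl 2-[3-(2-methyl-1,3-dioxolan-2-yl)propyl]-2-(2-oxoethyl)malonate
Product: 7 dimethyl 2-formyl-3-methylcyclohex-2-ene-1,1-dicarboxylate, via keto-aldehyde 6 (not isolated)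
Conditions: 1 M HCl, THF, rt; then piperidine, AcOH, toluene, 70 °C
Reagents that add atoms: water | O
Why: After ketal hydrolysis, an amine-mediated intramolecular aldol condensation (the enamine of the aldehyde attacks the methyl ketone through C5, then water is lost) should close ring A as the tetrasubstituted enal, because only the aldehyde forms an enamine readily, and no stereocenter is formed.

Step 4
Reactants: 7 dimethyl 2-formyl-3-methylcyclohex-2-ene-1,1-dicarboxylate
Product: 8 dimethyl 2-(hydroxymethyl)-3-methylcyclohex-2-ene-1,1-dicarboxylate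
Conditions: NaBH4, CeCl3·7H2O, MeOH, −78 °C
Reagents that add atoms: none
Why: Luche reduction should reduce the enal 1,2 without touching the esters, and the allylic alcohol is carried on crude and cold because the neighbouring malonate ester could lactonize it.

Step 5
Reactants: 8 dimethyl 2-(hydroxymethyl)-3-methylcyclohex-2-ene-1,1-dicarboxylate
Product: 10 dimethyl 3-methyl-2-[(phenylsulfonyl)methyl]cyclohex-2-ene-1,1-dicarboxylate, via allylic mesylate 9 (not isolated)
Conditions: MsCl, Et3N, CH2Cl2, −30 °C; then PhSO2Na, Bu4NI (cat.), DMF, 0 °C → rt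
Reagents that add atoms: sodium benzenesulfinate | [Na+].[O-]S(=O)c1ccccc1
Why: Mesylation and SN2 displacement by the sulfur of the sulfinate at the primary allylic carbon should give the allyl sulfone, the activating group that makes C6 (α) and C10 (γ) the two ends of one stabilized allyl anion.

Step 6
Reactants: 11 (−)-menthyl acrylate; 12 2,2-dimethoxyacetaldehyde
Product: 13 (−)-menthyl 3-hydroxy-4,4-dimethoxy-2-methylidenebutanoate (both C3 epimers)
Conditions: DABCO, 1,4-dioxane/H2O, rt
Reagents that add atoms: none
Why: The Morita–Baylis–Hillman reaction of the acrylate with this activated aldehyde should give the allylic alcohol that holds C7, C8, C17, C9 and C11, and its carbinol stereocenter may form as a mixture because it is erased in step 8.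

Step 7
Reactants: 13 (−)-menthyl 3-hydroxy-4,4-dimethoxy-2-methylidenebutanoate
Product: 14 (−)-menthyl 3-acetoxy-4,4-dimethoxy-2-methylidenebutanoate (both C3 epimers)
Conditions: Ac2O, DMAP (cat.), pyridine, CH2Cl2, 0 °C
Reagents that add atoms: acetic anhydride | CC(=O)OC(C)=O
Why: Acetylation of the secondary allylic alcohol should turn it into the leaving group needed for the SN2′ event of step 8.

Step 8
Reactants: 10 dimethyl 3-methyl-2-[(phenylsulfonyl)methyl]cyclohex-2-ene-1,1-dicarboxylate; 14 (−)-menthyl 3-acetoxy-4,4-dimethoxy-2-methylidenebutanoate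
Product: 16 5,5-dimethyl 2-(−)-menthyl 1-(dimethoxymethyl)-8a-methyl-4-(phenylsulfonyl)-1,2,3,5,6,7,8,8a-octahydronaphthalene-2,5,5-tricarboxylate (acetal group cis to the angular methyl; menthyl ester trans to the acetal group; ring configuration as in 24; separated from the diastereomer with the mirror-image ring), via open-chain allyl sulfone 15 (not isolated)
Conditions: KN(SiMe3)2 (1.05 equiv), THF, −78 °C; then 14, −78 → 0 °C; then KOt-Bu (0.3 equiv), t-BuOH, 0 → 40 °C
Reagents that add atoms: none
Why: Proposed new method: deprotonation of 10 gives the sulfone-stabilized allyl anion C6–C5=C10, whose unhindered α-carbon (C6) adds to the methylene terminus (C7) of 14 with loss of acetate (Michael addition/E1cB, the SN2′ substitution typical of Baylis–Hillman acetates) to give 15; catalytic KOt-Bu then removes the remaining C6–H and the γ-carbon (C10) of the regenerated allyl anion attacks the enoate β-carbon (C9), which closes ring B by a 6-endo-trig Michael addition and leaves a C5=C6 vinyl sulfone. The closest known reaction types are base-mediated [3+3] annulations of Baylis–Hillman acetates with 1,3-bis-nucleophiles (SN2′ alkylation, then intramolecular Michael addition) and the γ-selective conjugate additions of metallated allylic sulfones, sulfoxides and phosphine oxides; what is new is their combination in a ring closure that makes a quaternary carbon. The sequence needs α-attack first and γ-attack second: the first is secured by the primary α-carbanion next to a fully substituted γ-carbon, the second by ring size, because α-attack on C9 would give a cyclobutane. C10 and C9 are set in the Michael closure and C8 by protonation of the ester enolate; under the proton-transfer conditions the closure is reversible and C8 epimerizes, so the three centres should settle, from either alkene isomer and either C6 epimer of 15, in the most stable arrangement, with the C9 acetal group equatorial and cis to the axial C10 methyl and the C8 ester equatorial and trans to C9. The menthyl ester makes the two mirror-image ring configurations diastereomers, so the one drawn is separated by crystallization or chromatography and the other is returned to the equilibrating base, which regenerates both through retro-Michael opening.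

Step 9
Reactants: 16 bicyclic vinyl sulfone
Product: 17 5,5-dimethyl 2-(−)-menthyl 1-(dimethoxymethyl)-8a-methyl-1,2,3,5,6,7,8,8a-octahydronaphthalene-2,5,5-tricarboxylate (ring configuration as in 24)
Conditions: Na(Hg) (5% Na), Na2HPO4, MeOH/THF, −20 °C
Reagents that add atoms: none
Why: Reductive desulfonylation of the vinyl sulfone with buffered sodium amalgam should replace the sulfonyl group by hydrogen with the C5=C6 alkene kept in place, which removes the activating group without touching the stereocenters.

Step 10
Reactants: 17 desulfonylated octahydronaphthalene triester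
Product: 18 5,5-dimethyl 2-(−)-menthyl 1-(dimethoxymethyl)-8a-methyldecahydronaphthalene-2,5,5-tricarboxylate (4a-H trans to the 8a-methyl; ring configuration as in 24)
Conditions: Mn(dpm)3 (cat.; dpm = dipivaloylmethanate), PhSiH3, t-BuOOH, i-PrOH, rt
Reagents that add atoms: none
Why: Metal-hydride hydrogen-atom-transfer hydrogenation should add a hydrogen atom to C6 of the hindered alkene, and the tertiary C5 radical should take up hydrogen from the face opposite the axial C10 methyl and the axial C4 ester, which sets C5 and gives the more stable trans ring fusion.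

Step 11
Reactants: 18 trans-decalin triester acetal
Product: 19 5,5-dimethyl 2-(−)-menthyl 1-formyl-8a-methyldecahydronaphthalene-2,5,5-tricarboxylate (ring configuration as in 24)
Conditions: 1 M HCl, THF, 0 °C → rt
Reagents that add atoms: water | O
Why: Acid hydrolysis of the dimethyl acetal should unveil the C11 aldehyde while the esters survive, and C9, now α to the aldehyde, already holds its more stable equatorial configuration.

Step 12
Reactants: 19 trans-decalin triester aldehyde
Product: 20 5,5-dimethyl 2-(−)-menthyl 1-ethenyl-8a-methyldecahydronaphthalene-2,5,5-tricarboxylate (ring configuration as in 24)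
Conditions: Ph3PCH3Br, KN(SiMe3)2, THF, 0 °C; then 19, −78 → 0 °C
Reagents that add atoms: methyltriphenylphosphonium bromide | C[P+](c1ccccc1)(c1ccccc1)c1ccccc1.[Br-]
Why: Wittig methylenation should convert the aldehyde into the C11=C12 vinyl group chemoselectively in the presence of the esters at low temperature.

Step 13
Reactants: 20 trans-decalin triester alkene
Product: 21 [(1R,2S,4aS,8aS)-1-ethenyl-8a-methyloctahydronaphthalene-2,5,5(1H)-triyl]trimethanol
Conditions: LiAlH4, THF, 0 → 60 °C; aqueous NaOH work-up
Reagents that add atoms: none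
Why: Exhaustive hydride reduction should turn the C4 malonate and the C17 menthyl ester into the three hydroxymethyl groups and release the auxiliary as menthol, while the isolated vinyl group is inert.

Step 14
Reactants: 21 vinyl triol; 22 3-bromofuran-2(5H)-one
Product: 24 3-{2-[(1R,2S,4aS,8aS)-2,5,5-tris(hydroxymethyl)-8a-methyldecahydronaphthalen-1-yl]ethyl}furan-2(5H)-one, via tris(borinate) alkylborane 23 (not isolated)
Conditions: 9-BBN (4.5 equiv), THF, 0 °C → rt; then 22, PdCl2(dppf), AsPh3, Cs2CO3, DMF/H2O, rt
Reagents that add atoms: none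
Why: Anti-Markovnikov hydroboration of the vinyl group (the excess 9-BBN takes up the three hydroxyls as borinates, which are freed again by the aqueous base) followed by B-alkyl Suzuki–Miyaura coupling with the α-bromobutenolide should form C12–C13 and complete the α-substituted butenolide without touching any stereocenter.

## Compound list

1 | dimethyl allylmalonate | C=CCC(C(=O)OC)C(=O)OC | starting material
2 | 2-(3-chloropropyl)-2-methyl-1,3-dioxolane | CC1(CCCCl)OCCO1 | starting material
3 | dimethyl 2-allyl-2-[3-(2-methyl-1,3-dioxolan-2-yl)propyl]malonate | C=CCC(CCCC1(C)OCCO1)(C(=O)OC)C(=O)OC | intermediate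
4 | ozonide (1,2,4-trioxolane) of 3; not isolated | COC(=O)C(CCCC1(C)OCCO1)(CC1OCOO1)C(=O)OC | intermediate
5 | dimethyl 2-[3-(2-methyl-1,3-dioxolan-2-yl)propyl]-2-(2-oxoethyl)malonate | COC(=O)C(CCCC1(C)OCCO1)(CC=O)C(=O)OC | intermediate
6 | dimethyl 2-(2-oxoethyl)-2-(4-oxopentyl)malonate; not isolated | COC(=O)C(CCCC(C)=O)(CC=O)C(=O)OC | intermediate
7 | dimethyl 2-formyl-3-methylcyclohex-2-ene-1,1-dicarboxylate | CC1=C(C=O)C(C(=O)OC)(C(=O)OC)CCC1 | intermediate
8 | dimethyl 2-(hydroxymethyl)-3-methylcyclohex-2-ene-1,1-dicarboxylate | CC1=C(CO)C(C(=O)OC)(C(=O)OC)CCC1 | intermediate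
9 | dimethyl 3-methyl-2-{[(methylsulfonyl)oxy]methyl}cyclohex-2-ene-1,1-dicarboxylate; not isolated | CC1=C(COS(C)(=O)=O)C(C(=O)OC)(C(=O)OC)CCC1 | intermediate
10 | dimethyl 3-methyl-2-[(phenylsulfonyl)methyl]cyclohex-2-ene-1,1-dicarboxylate | CC1=C(CS(=O)(=O)c2ccccc2)C(C(=O)OC)(C(=O)OC)CCC1 | intermediate
11 | (−)-menthyl acrylate [(1R,2S,5R)-2-isopropyl-5-methylcyclohexyl prop-2-enoate] | C=CC(=O)O[C@@H]1C[C@H](C)CC[C@H]1C(C)C | starting material
12 | 2,2-dimethoxyacetaldehyde | COC(OC)C=O | starting material
13 | (−)-menthyl 3-hydroxy-4,4-dimethoxy-2-methylidenebutanoate (both C3 epimers) | COC(OC)C(O)C(=C)C(=O)O[C@@H]1C[C@H](C)CC[C@H]1C(C)C | intermediate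
14 | (−)-menthyl 3-acetoxy-4,4-dimethoxy-2-methylidenebutanoate (both C3 epimers) | COC(OC)C(OC(C)=O)C(=C)C(=O)O[C@@H]1C[C@H](C)CC[C@H]1C(C)C | intermediate
15 | (−)-menthyl 2-[2-(6,6-bis(methoxycarbonyl)-2-methylcyclohex-1-en-1-yl)-2-(phenylsulfonyl)ethyl]-4,4-dimethoxybut-2-enoate (E/Z and C-epimer mixture); not isolated | CC1=C(C(CC(=CC(OC)OC)C(=O)O[C@@H]2C[C@H](C)CC[C@H]2C(C)C)S(=O)(=O)c2ccccc2)C(C(=O)OC)(C(=O)OC)CCC1 | intermediate
16 | 5,5-dimethyl 2-(−)-menthyl 1-(dimethoxymethyl)-8a-methyl-4-(phenylsulfonyl)-1,2,3,5,6,7,8,8a-octahydronaphthalene-2,5,5-tricarboxylate | C[C@@]12CCCC(C(=O)OC)(C(=O)OC)C1=C(S(=O)(=O)c3ccccc3)C[C@H](C(=O)O[C@@H]3C[C@H](C)CC[C@H]3C(C)C)[C@H]2C(OC)OC | intermediate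
17 | 5,5-dimethyl 2-(−)-menthyl 1-(dimethoxymethyl)-8a-methyl-1,2,3,5,6,7,8,8a-octahydronaphthalene-2,5,5-tricarboxylate | C[C@@]12CCCC(C(=O)OC)(C(=O)OC)C1=CC[C@H](C(=O)O[C@@H]3C[C@H](C)CC[C@H]3C(C)C)[C@H]2C(OC)OC | intermediate
18 | 5,5-dimethyl 2-(−)-menthyl 1-(dimethoxymethyl)-8a-methyldecahydronaphthalene-2,5,5-tricarboxylate (trans-fused) | C[C@@]12CCCC(C(=O)OC)(C(=O)OC)[C@H]1CC[C@H](C(=O)O[C@@H]3C[C@H](C)CC[C@H]3C(C)C)[C@H]2C(OC)OC | intermediate
19 | 5,5-dimethyl 2-(−)-menthyl 1-formyl-8a-methyldecahydronaphthalene-2,5,5-tricarboxylate | C[C@@]12CCCC(C(=O)OC)(C(=O)OC)[C@H]1CC[C@H](C(=O)O[C@@H]3C[C@H](C)CC[C@H]3C(C)C)[C@H]2C=O | intermediate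
20 | 5,5-dimethyl 2-(−)-menthyl 1-ethenyl-8a-methyldecahydronaphthalene-2,5,5-tricarboxylate | C[C@@]12CCCC(C(=O)OC)(C(=O)OC)[C@H]1CC[C@H](C(=O)O[C@@H]3C[C@H](C)CC[C@H]3C(C)C)[C@H]2C=C | intermediate
21 | [(1R,2S,4aS,8aS)-1-ethenyl-8a-methyloctahydronaphthalene-2,5,5(1H)-triyl]trimethanol | C[C@@]12CCCC(CO)(CO)[C@H]1CC[C@H](CO)[C@H]2C=C | intermediate
22 | 3-bromofuran-2(5H)-one | O=C1OCC=C1Br | starting material
23 | B-alkyl-9-BBN adduct of 21 with the three hydroxyls as 9-BBN borinates; not isolated | C[C@@]12CCCC(COB3C4CCCC3CCC4)(COB3C4CCCC3CCC4)[C@H]1CC[C@H](COB3C4CCCC3CCC4)[C@H]2CCB3C4CCCC3CCC4 | intermediate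
24 | 3-{2-[(1R,2S,4aS,8aS)-2,5,5-tris(hydroxymethyl)-8a-methyldecahydronaphthalen-1-yl]ethyl}furan-2(5H)-one | C[C@@]12CCCC(CO)(CO)[C@H]1CC[C@H](CO)[C@H]2CCC1=CCOC1=O | target

## Step count and risks

Total steps: 14. Longest linear sequence: 12 steps (steps 1–5 and 8–14).

Steps most likely to fail:

1. Step 8 (Proposed new method). What may go wrong: the γ-attack on the congested enoate may lose to reprotonation, and allylic strain between the sulfonyl group and the C4 esters may push the reversible closure back to the open chain; separation of the two menthyl diastereomers may also be poor. Fallback with known chemistry, setting out from 10 and 14: only the first stage is run (KN(SiMe3)2, THF, −78 → −40 °C, acetic acid quench) and the open-chain allyl sulfone 15 is isolated. The allylic sulfone is then cleaved with buffered Na(Hg) to the desulfonylated diene ester F1. Ring B is closed by an iron-hydride hydrogen-atom-transfer radical conjugate addition (Fe(acac)3, PhSiH3, EtOH, 60 °C), in which hydrogen-atom transfer to the C5=C10 alkene gives the tertiary C10 radical that adds 6-endo to C9. After equilibration of C8 with KOt-Bu/t-BuOH and separation of the menthyl diastereomers, this comes back to the route at 18, so steps 9 and 10 fall away.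

2. Step 10. What may go wrong: the alkene lies between two quaternary carbons, so hydrogen-atom transfer may be slow, and hydrogen delivery to the C5 radical may show poor facial selectivity and give some cis-fused product. Fallback, setting out from 17: hydroboration from the face opposite the C10 methyl (BH3·SMe2, THF; then NaBO3·4H2O) should give the 4-hydroxy trans-decalin F2 (hydroxyl at C6, cis to the new C5–H). Its imidazolylthiocarbonyl derivative F3 (1,1′-thiocarbonyldiimidazole, DMAP) is then deoxygenated with Bu3SnH and AIBN (Barton–McCombie), which comes back to the route at 18.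

3. Step 14. What may go wrong: the free hydroxyls may interfere with hydroboration and transmetallation, and the base-sensitive bromobutenolide may decompose before it couples. Fallback, setting out from 21: all three hydroxyls are silylated (t-BuMe2SiCl, imidazole, DMF) to the tris(silyl) ether F4. Hydroboration and oxidation (9-BBN; then NaBO3·4H2O) give the primary alcohol F5, and Dess–Martin oxidation gives the aldehyde F6. A Wittig reaction with 3-(triphenylphosphoranylidene)dihydrofuran-2(3H)-one gives the (E)-alkylidene lactone F7. The double bond is moved into the lactone ring with RhCl3·3H2O in hot ethanol to give the silyl-protected butenolide F8, and HF·pyridine removes the silyl groups, which comes back to the route at 24.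

## Further compounds

F1 | step 8 | (−)-menthyl 2-[2-(6,6-bis(methoxycarbonyl)-2-methylcyclohex-1-en-1-yl)ethyl]-4,4-dimethoxybut-2-enoate (E/Z mixture) | CC1=C(CCC(=CC(OC)OC)C(=O)O[C@@H]2C[C@H](C)CC[C@H]2C(C)C)C(C(=O)OC)(C(=O)OC)CCC1
F2 | step 10 | 5,5-dimethyl 2-(−)-menthyl 1-(dimethoxymethyl)-4-hydroxy-8a-methyldecahydronaphthalene-2,5,5-tricarboxylate (trans-fused; hydroxyl cis to 4a-H) | C[C@@]12CCCC(C(=O)OC)(C(=O)OC)[C@H]1[C@H](O)C[C@H](C(=O)O[C@@H]3C[C@H](C)CC[C@H]3C(C)C)[C@H]2C(OC)OC
F3 | step 10 | O-(imidazol-1-ylthiocarbonyl) derivative of F2 | C[C@@]12CCCC(C(=O)OC)(C(=O)OC)[C@H]1[C@H](OC(=S)n3ccnc3)C[C@H](C(=O)O[C@@H]3C[C@H](C)CC[C@H]3C(C)C)[C@H]2C(OC)OC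
F4 | step 14 | tris(tert-butyldimethylsilyl) ether of 21 | C[C@@]12CCCC(CO[Si](C)(C)C(C)(C)C)(CO[Si](C)(C)C(C)(C)C)[C@H]1CC[C@H](CO[Si](C)(C)C(C)(C)C)[C@H]2C=C
F5 | step 14 | 2-[(1R,2S,4aS,8aS)-2,5,5-tris(tert-butyldimethylsilyloxymethyl)-8a-methyldecahydronaphthalen-1-yl]ethanol | C[C@@]12CCCC(CO[Si](C)(C)C(C)(C)C)(CO[Si](C)(C)C(C)(C)C)[C@H]1CC[C@H](CO[Si](C)(C)C(C)(C)C)[C@H]2CCO
F6 | step 14 | 2-[(1R,2S,4aS,8aS)-2,5,5-tris(tert-butyldimethylsilyloxymethyl)-8a-methyldecahydronaphthalen-1-yl]acetaldehyde | C[C@@]12CCCC(CO[Si](C)(C)C(C)(C)C)(CO[Si](C)(C)C(C)(C)C)[C@H]1CC[C@H](CO[Si](C)(C)C(C)(C)C)[C@H]2CC=O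
F7 | step 14 | (E)-3-{2-[2,5,5-tris(tert-butyldimethylsilyloxymethyl)-8a-methyldecahydronaphthalen-1-yl]ethylidene}dihydrofuran-2(3H)-one (ring configuration as in 24) | C[C@@]12CCCC(CO[Si](C)(C)C(C)(C)C)(CO[Si](C)(C)C(C)(C)C)[C@H]1CC[C@H](CO[Si](C)(C)C(C)(C)C)[C@H]2C/C=C1/C(=O)OCC1
F8 | step 14 | tris(tert-butyldimethylsilyl) ether of 24 | C[C@@]12CCCC(CO[Si](C)(C)C(C)(C)C)(CO[Si](C)(C)C(C)(C)C)[C@H]1CC[C@H](CO[Si](C)(C)C(C)(C)C)[C@H]2CCC1=CCOC1=O
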